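**Plan**
- The target is the C2-symmetric (2R,3R)-2,3-bis(4-hydroxy-3,5-dimethoxybenzyl)butane-1,4-diol. It consists of two identical aryl–C3 halves with no ring besides the two benzene rings, joined at C8–C8' (C2–C3 of the butanediol), the bond between its only two stereocentres.
- Retrosynthesis: the two phenols are masked as benzyl ethers and C9/C9' are raised to acyl oxazolidinones. The single C8–C8' bond is then cut to give two copies of one N-(3-arylpropanoyl)oxazolidinone. Its N-acyl bond and ArO–benzyl bond lead back to sinapic acid.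
- Forward: sinapic acid → dihydro acid → O-benzyl acid → imide → oxidative enolate dimerisation (the chain is joined, no ring forms) → LiBH4 cleavage to the 1,4-diol → hydrogenolysis.
- Stereochemistry: both centres arise in the dimerisation. Each is set by the (S)-4-benzyl group of its own oxazolidinone (bonding anti to that group gives R at C8 and C8'), and no later step touches them.

Key step: step 4

Remark: lignan numbering is used for the side chain (C7 benzylic CH2, C8 methine, C9 oxygenated carbon, primed numbers for the second half), and LiN(iPr)2 is taken from a commercial solution.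

**Route**

Step 1
Reactants: 1 sinapic acid ((E)-3-(4-hydroxy-3,5-dimethoxyphenyl)prop-2-enoic acid)
Product: 2 3-(4-hydroxy-3,5-dimethoxyphenyl)propanoic acid
Conditions: H2 (1 atm), 10% Pd/C, MeOH, rt
Reagents that add atoms: none
Why: Heterogeneous catalytic hydrogenation saturates the cinnamic C=C and leaves arene, phenol and acid alone; it is placed before any benzyl group is present.

Step 2
Reactants: 2 3-(4-hydroxy-3,5-dimethoxyphenyl)propanoic acid; 3 benzyl bromide
Product: 5 3-(4-benzyloxy-3,5-dimethoxyphenyl)propanoic acid, via benzyl ester benzyl ether 4 (not isolated)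
Conditions: BnBr (2.3 equiv), K2CO3, DMF, 60 °C; then 2 M NaOH, MeOH, 60 °C; then HCl to pH 2
Reagents that add atoms: benzyl bromide 3, BrCc1ccccc1; sodium hydroxide, [Na+].[OH-]
Why: Williamson etherification benzylates phenoxide and carboxylate, and saponification in the same pot returns the acid while the aryl benzyl ether, which masks the oxidation-prone phenol for step 4, is stable to hydroxide.

Step 3
Reactants: 5 3-(4-benzyloxy-3,5-dimethoxyphenyl)propanoic acid; 6 (S)-4-benzyloxazolidin-2-one
Product: 8 (S)-4-benzyl-3-[3-(4-benzyloxy-3,5-dimethoxyphenyl)propanoyl]oxazolidin-2-one, via mixed pivalic anhydride 7 (not isolated)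
Conditions: PivCl, Et3N, THF, −20 °C; then LiCl, 6, −20 °C to rt
Reagents that add atoms: none
Why: N-acylation of the oxazolidinone through the mixed pivalic anhydride with LiCl/Et3N activation (Evans imide formation) occurs at the unhindered arylpropanoyl carbonyl of 7 and does not involve the stereocentre of 6.

Step 4
Reactants: 8 (S)-4-benzyl-3-[3-(4-benzyloxy-3,5-dimethoxyphenyl)propanoyl]oxazolidin-2-one (two molecules)
Product: 10 (4S,4'S)-3,3'-[(2R,3R)-2,3-bis(4-benzyloxy-3,5-dimethoxybenzyl)succinyl]bis(4-benzyloxazolidin-2-one), via lithium Z-enolate 9 (not isolated)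
Conditions: LiN(iPr)2 (1.1 equiv), THF, −78 °C; then CuCl2 (1.2 equiv), DMF, −78 °C to rt
Reagents that add atoms: none
Why: LiN(iPr)2 removes the C8 proton to give the lithium-chelated Z-enolate 9, and CuCl2 oxidises it by one electron (divalent copper going to monovalent copper) to a copper-associated α-imido radical that joins a second enolate carbon, or a second radical, to form the C8–C8' bond. The closest known reaction type is the CuCl2-mediated oxidative homocoupling of lithium enolates of chiral N-(3-arylpropanoyl)oxazolidinones, which gives 2,3-disubstituted succinyl bis-imides. No ring is closed; one acyclic C–C bond and two stereocentres (C8 and C8') result. Each new centre is controlled by the C4 benzyl group of its own oxazolidinone: in the chelated Z-enolate that group covers one face, so both carbons bond on the open Si face in the same sense as in Evans alkylation, and the S auxiliary should therefore give R at C8 and at C8'. The step needs like-sense facial selectivity at both carbons (R,R over meso and S,S) and oxidation of the enolate in preference to the electron-rich ring; the first is secured by the two identical auxiliaries and the fixed enolate geometry, the second by the far lower oxidation potential of the enolate at −78 °C and the benzyl cap on the phenol.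

Step 5
Reactants: 10 (4S,4'S)-3,3'-[(2R,3R)-2,3-bis(4-benzyloxy-3,5-dimethoxybenzyl)succinyl]bis(4-benzyloxazolidin-2-one)
Product: 11 (2R,3R)-2,3-bis(4-benzyloxy-3,5-dimethoxybenzyl)butane-1,4-diol
Conditions: LiBH4 (6 equiv), MeOH (6 equiv), THF, 0 °C to rt; aq NH4Cl
Reagents that add atoms: none
Why: Reductive cleavage of N-acyloxazolidinones with LiBH4 delivers hydride to the lithium-activated exocyclic carbonyls, and any lactone formed when the first alkoxide attacks the second imide is reduced to the same diol; neither α-centre is deprotonated, so R,R is kept and auxiliary 6 is returned.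

Step 6
Reactants: 11 (2R,3R)-2,3-bis(4-benzyloxy-3,5-dimethoxybenzyl)butane-1,4-diol
Product: 12 (2R,3R)-2,3-bis(4-hydroxy-3,5-dimethoxybenzyl)butane-1,4-diol (5,5'-dimethoxysecoisolariciresinol)
Conditions: H2 (1 atm), 10% Pd/C, MeOH/EtOAc, rt
Reagents that add atoms: none
Why: Catalytic hydrogenolysis cleaves the two aryl benzyl ethers, while the aliphatic C–O bonds, the methyl ethers and both stereocentres are inert.

**Compound list**
1 | sinapic acid | COc1cc(/C=C/C(=O)O)cc(OC)c1O | starting material
2 | 3-(4-hydroxy-3,5-dimethoxyphenyl)propanoic acid | COc1cc(CCC(=O)O)cc(OC)c1O | intermediate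
3 | benzyl bromide | BrCc1ccccc1 | starting material
4 | benzyl 3-(4-benzyloxy-3,5-dimethoxyphenyl)propanoate | COc1cc(CCC(=O)OCc2ccccc2)cc(OC)c1OCc1ccccc1 | intermediate
5 | 3-(4-benzyloxy-3,5-dimethoxyphenyl)propanoic acid | COc1cc(CCC(=O)O)cc(OC)c1OCc1ccccc1 | intermediate
6 | (S)-4-benzyloxazolidin-2-one | O=C1N[C@@H](Cc2ccccc2)CO1 | starting material
7 | 3-(4-benzyloxy-3,5-dimethoxyphenyl)propanoic pivalic anhydride | COc1cc(CCC(=O)OC(=O)C(C)(C)C)cc(OC)c1OCc1ccccc1 | intermediate
8 | (S)-4-benzyl-3-[3-(4-benzyloxy-3,5-dimethoxyphenyl)propanoyl]oxazolidin-2-one | COc1cc(CCC(=O)N2[C@@H](Cc3ccccc3)COC2=O)cc(OC)c1OCc1ccccc1 | intermediate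
9 | lithium (Z)-enolate of 8 | COc1cc(C/C=C(\O[Li])N2[C@@H](Cc3ccccc3)COC2=O)cc(OC)c1OCc1ccccc1 | intermediate
10 | (4S,4'S)-3,3'-[(2R,3R)-2,3-bis(4-benzyloxy-3,5-dimethoxybenzyl)succinyl]bis(4-benzyloxazolidin-2-one) | COc1cc(C[C@@H](C(=O)N2[C@@H](Cc3ccccc3)COC2=O)[C@H](C(=O)N2[C@@H](Cc3ccccc3)COC2=O)Cc2cc(OC)c(OCc3ccccc3)c(OC)c2)cc(OC)c1OCc1ccccc1 | intermediate
11 | (2R,3R)-2,3-bis(4-benzyloxy-3,5-dimethoxybenzyl)butane-1,4-diol | COc1cc(C[C@@H](CO)[C@H](CO)Cc2cc(OC)c(OCc3ccccc3)c(OC)c2)cc(OC)c1OCc1ccccc1 | intermediate
12 | (2R,3R)-2,3-bis(4-hydroxy-3,5-dimethoxybenzyl)butane-1,4-diol (5,5'-dimethoxysecoisolariciresinol) | COc1cc(C[C@@H](CO)[C@H](CO)Cc2cc(OC)c(O)c(OC)c2)cc(OC)c1O | target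

**Step count**
Total steps: 6. Longest linear sequence: 6 steps (1 to 12).

**Steps most likely to fail**

1. Step 4. Facial control at the two enolate carbons may be incomplete, and chlorine transfer from CuCl2 to the enolate or simple reprotonation may compete. Either would lower the share of the R,R dimer and make its separation from the meso and S,S dimers difficult. The fallback sets out from 8 and returns at 11. It forms C8–C8' by alkylation and adds the second arylmethyl group afterwards.
   - The sodium enolate of 8 (NaN(SiMe3)2, THF, −78 °C) is alkylated with tert-butyl bromoacetate anti to the auxiliary benzyl group. This should give tert-butyl (3R)-3-(4-benzyloxy-3,5-dimethoxybenzyl)-4-[(4S)-4-benzyl-2-oxooxazolidin-3-yl]-4-oxobutanoate F1.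
   - LiBH4 in THF/MeOH at 0 °C reduces only the imide and should give tert-butyl (3R)-3-(4-benzyloxy-3,5-dimethoxybenzyl)-4-hydroxybutanoate F2. Catalytic TsOH in warm toluene closes it to (4R)-4-(4-benzyloxy-3,5-dimethoxybenzyl)dihydrofuran-2(3H)-one F3.
   - In parallel, commercial 4-benzyloxy-3,5-dimethoxybenzaldehyde is reduced with NaBH4 in MeOH to (4-benzyloxy-3,5-dimethoxyphenyl)methanol F4. PBr3 in Et2O converts it into 4-benzyloxy-3,5-dimethoxybenzyl bromide F5.
   - The lithium enolate of F3 (LiN(SiMe3)2, THF, −78 °C) is alkylated with F5 trans to the C4 substituent. This should give (3R,4R)-3,4-bis(4-benzyloxy-3,5-dimethoxybenzyl)dihydrofuran-2(3H)-one F6, and LiAlH4 in THF opens the lactone to diol 11.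

2. Step 5. Hydride may attack the ring carbonyl of the crowded imides, opening the oxazolidinone and losing auxiliary, or the reduction may stall at the lactone stage. The fallback sets out from 10 and returns at 11; it hydrolyses first and reduces second. LiOH/H2O2 in THF/H2O at 0 °C, where the hydroperoxide anion attacks the exocyclic carbonyl even of hindered imides, should give (2R,3R)-2,3-bis(4-benzyloxy-3,5-dimethoxybenzyl)succinic acid F7 and free 6. LiAlH4 in THF then reduces the diacid to 11.

3. Step 6. Hydrogenolysis of the two benzyl ethers, each flanked by two methoxy groups, may be slow or incomplete, for instance through catalyst poisoning by boron or amine residues from step 5. The fallback sets out from 11 and returns at 12. It replaces hydrogenolysis by Lewis-acid dealkylation: BCl3 with pentamethylbenzene as benzyl-cation scavenger in CH2Cl2 at −78 °C, then MeOH quench. This cleaves aryl benzyl ethers and should spare the aryl methyl ethers at this temperature. It makes no new compound (F0).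

**Further compounds**
F1 | step 4 | tert-butyl (3R)-3-(4-benzyloxy-3,5-dimethoxybenzyl)-4-[(4S)-4-benzyl-2-oxooxazolidin-3-yl]-4-oxobutanoate | COc1cc(C[C@@H](C(=O)N2[C@@H](Cc3ccccc3)COC2=O)CC(=O)OC(C)(C)C)cc(OC)c1OCc1ccccc1
F2 | step 4 | tert-butyl (3R)-3-(4-benzyloxy-3,5-dimethoxybenzyl)-4-hydroxybutanoate | COc1cc(C[C@@H](CO)CC(=O)OC(C)(C)C)cc(OC)c1OCc1ccccc1
F3 | step 4 | (4R)-4-(4-benzyloxy-3,5-dimethoxybenzyl)dihydrofuran-2(3H)-one | O=C1C[C@@H](Cc2cc(OC)c(OCc3ccccc3)c(OC)c2)CO1
F4 | step 4 | (4-benzyloxy-3,5-dimethoxyphenyl)methanol | COc1cc(CO)cc(OC)c1OCc1ccccc1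
F5 | step 4 | 4-benzyloxy-3,5-dimethoxybenzyl bromide | COc1cc(CBr)cc(OC)c1OCc1ccccc1
F6 | step 4 | (3R,4R)-3,4-bis(4-benzyloxy-3,5-dimethoxybenzyl)dihydrofuran-2(3H)-one | COc1cc(C[C@H]2COC(=O)[C@@H]2Cc3cc(OC)c(OCc4ccccc4)c(OC)c3)cc(OC)c1OCc1ccccc1
F7 | step 5 | (2R,3R)-2,3-bis(4-benzyloxy-3,5-dimethoxybenzyl)succinic acid | COc1cc(C[C@@H](C(=O)O)[C@H](C(=O)O)Cc2cc(OC)c(OCc3ccccc3)c(OC)c2)cc(OC)c1OCc1ccccc1
F0 | step 6 | none | none
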